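**Retrosynthetic overview**

1. Target 15 ⇒ bromo-depsidone 12 + silyl enol ether 14. The ring A aryl–CH2 bond is made last (palladium/tin-enolate coupling), so the 2-oxoheptyl ketone never meets an activated acid or a base.
2. 12 ⇒ seco acid 11 by dehydrative lactonisation; the seven-membered dioxepinone is the last ring formed.
3. 11 ⇒ diaryl ether diacid 7 + ylide 9 (key step). The ring B aryl–CH2 bond is made with reversed polarity: an aryl–rhodium from carboxylate-directed C–H metalation attacks the α-carbon of an α-oxo carbenoid (enolonium-type carbon from a β-keto sulfoxonium ylide). Two innately nucleophilic carbons (arene carbon and ketone α-carbon) are joined; acid then closes oxane and δ-lactone (spiroketal, first rings formed).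
4. 7 ⇒ 2 + 6 (copper Ullmann diaryl ether); 2 from 3,5-dibromoanisole, 6 from 5-bromo-2,4-dihydroxybenzoic acid.
5. 9 ⇒ (R)-δ-hexalactone 8, which supplies the R methyl carbinol centre; the S spiro centre follows under thermodynamic control.

Assumption: (6R)-6-methyloxan-2-one (8) is bought as the single enantiomer. Ring A is the methoxy ring; ring B is the trioxygenated ring, numbered as a benzoic acid (C1 = carboxyl carbon). PMB = 4-methoxybenzyl.

**Route**

Step 1
Reactants: 1 1,3-dibromo-5-methoxybenzene
Product: 2 2,6-dibromo-4-methoxybenzoic acid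
Conditions: LiN(iPr)2 (1.1 equiv), THF, −78 °C, 1 h; CO2 (g), −78 °C → rt; aq. HCl
Reagents that add atoms: carbon dioxide, O=C=O
Why: Directed ortho-lithiation removes the most acidic proton, the one flanked by both bromines, and the aryllithium is carboxylated.

Step 2
Reactants: 3 5-bromo-2,4-dihydroxybenzoic acid
Product: 4 4-methoxybenzyl 5-bromo-2,4-bis[(4-methoxybenzyl)oxy]benzoate
Conditions: 4-methoxybenzyl chloride (3.5 equiv), K2CO3 (4 equiv), Bu4NI (cat.), DMF, 70 °C
Reagents that add atoms: 4-methoxybenzyl chloride, COc1ccc(CCl)cc1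
Why: Exhaustive Williamson O-alkylation of the carboxylate and both phenols avoids any selectivity question.

Step 3
Reactants: 4 4-methoxybenzyl 5-bromo-2,4-bis[(4-methoxybenzyl)oxy]benzoate
Product: 6 5-hydroxy-2,4-bis[(4-methoxybenzyl)oxy]benzoic acid, via bromo acid potassium salt 5 (not isolated)
Conditions: Pd2(dba)3 (2 mol %), tBuXPhos (8 mol %), KOH (6 equiv), 1,4-dioxane/H2O 1:1, 100 °C, argon; cold aq. HCl to pH 3
Reagents that add atoms: potassium hydroxide, [K+].[OH-]
Why: Hydroxide saponifies the ester and zerovalent palladium with a bulky biarylphosphine catalyses C–O coupling of the aryl bromide with hydroxide (Buchwald-type hydroxylation); the PMB ethers are base-stable, which leaves O5 as the only free phenol.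

Step 4
Reactants: 2 2,6-dibromo-4-methoxybenzoic acid (2 equiv); 6 5-hydroxy-2,4-bis[(4-methoxybenzyl)oxy]benzoic acid
Product: 7 2-bromo-6-{5-carboxy-2,4-bis[(4-methoxybenzyl)oxy]phenoxy}-4-methoxybenzoic acid
Conditions: CuI (20 mol %), N,N-dimethylglycine (40 mol %), Cs2CO3 (5 equiv), DMF, 90 °C, argon; aq. citric acid
Reagents that add atoms: none
Why: Ullmann diaryl ether condensation at monovalent copper, accelerated by the ortho-carboxylate of 2; the excess of the symmetric dibromo acid favours mono-substitution.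

Step 5
Reactants: 8 (6R)-6-methyloxan-2-one
Product: 9 (6R)-1-[dimethyl(oxo)-λ6-sulfanylidene]-6-hydroxyheptan-2-one
Conditions: Me3S(O)I (2.2 equiv), KOtBu (2.2 equiv), THF, reflux, 2 h; then 8, 0 °C → rt
Reagents that add atoms: trimethylsulfoxonium iodide, C[S+](C)(C)=O.[I-]
Why: Dimethylsulfoxonium methylide opens the lactone by acyl substitution (Corey–Chaykovsky-type ylide acylation) to the stable β-keto ylide; the remote R carbinol centre is not touched.

Step 6 (key step)
Reactants: 7 2-bromo-6-{5-carboxy-2,4-bis[(4-methoxybenzyl)oxy]phenoxy}-4-methoxybenzoic acid; 9 (6R)-1-[dimethyl(oxo)-λ6-sulfanylidene]-6-hydroxyheptan-2-one (2 equiv)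
Product: 11 2-bromo-6-{[(3S,6'R)-6,8-dihydroxy-6'-methyl-1-oxospiro[isochromane-3,2'-oxan]-5-yl]oxy}-4-methoxybenzoic acid, via hydroxy keto diacid 10 (not isolated)
Conditions: [Cp*Rh(MeCN)3](SbF6)2 (8 mol %), NaOAc (1 equiv), CF3CH2OH, 50 °C, 16 h; evaporate; CF3CO2H/CH2Cl2 1:4, anisole (20 equiv), 0 °C → rt, 1 h
Reagents that add atoms: none
Why: Proposed new method: carboxylate-assisted metalation of the only ortho C–H of ring B (C6; the ring A carboxylate has no ortho hydrogen) gives a five-membered rhodacycle, the ylide carbon binds and loses DMSO to form an α-oxo rhodium carbene, and 1,1-migratory insertion moves the aryl group onto the ketone α-carbon, which reacts here as an electrophilic enolonium-type carbon instead of as an enolate, before protonolysis releases 10 and trivalent rhodium (redox-neutral; intramolecular O–H insertion of 9 would need a seven-membered ring and is slow); the closest known reaction type is the Cp*Rh-catalysed carboxylate-directed C–H acylmethylation/annulation of benzoic acids with β-keto sulfoxonium ylides to isocoumarins, here intercepted by the tethered δ-hydroxyl; CF3CO2H then cleaves both PMB ethers and closes hemiketal and δ-lactone, and under these equilibrating conditions the spiro centre settles as the anomerically stabilised (3S) isomer with the pre-set (6'R) methyl equatorial.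

Step 7
Reactants: 11 2-bromo-6-{[(3S,6'R)-6,8-dihydroxy-6'-methyl-1-oxospiro[isochromane-3,2'-oxan]-5-yl]oxy}-4-methoxybenzoic acid
Product: 12 bromo-depsidone (the target skeleton with Br in place of the 2-oxoheptyl group on ring A; spiro centre S, methyl centre R)
Conditions: DCC (1.5 equiv), DMAP (0.1 equiv), CH2Cl2 (0.005 M), 0 °C → rt
Reagents that add atoms: none
Why: Steglich-type dehydrative lactonisation; only the 6-OH next to the ether oxygen can reach the ring A carboxyl (seven-membered ring), the 8-OH is chelated to the lactone carbonyl and too far away, and no ketone is present that could divert the activated acid to an enol lactone.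

Step 8
Reactants: 13 heptan-2-one
Product: 14 (hept-1-en-2-yloxy)trimethylsilane
Conditions: LiN(iPr)2 (1.05 equiv), THF, −78 °C; Me3SiCl, −78 °C → rt
Reagents that add atoms: chlorotrimethylsilane, C[Si](C)(C)Cl
Why: Kinetic deprotonation at the methyl group and O-silylation give the terminal silyl enol ether.

Step 9
Reactants: 12 bromo-depsidone; 14 (hept-1-en-2-yloxy)trimethylsilane (2 equiv)
Product: 15 target CNP0301127.1
Conditions: PdCl2[P(o-tol)3]2 (5 mol %), Bu3SnF (1.5 equiv), toluene, 80 °C
Reagents that add atoms: none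
Why: Kuwajima–Urabe/Migita ketone α-arylation: oxidative addition of the aryl bromide to zerovalent palladium, transmetalation with the tin enolate formed in situ from 14 and Bu3SnF, and reductive elimination give the benzyl ketone under neutral, base-free conditions that spare the depsidone ester, the spiroketal lactone and both stereocentres.

**Compound list**

1 | 1,3-dibromo-5-methoxybenzene | COc1cc(Br)cc(Br)c1 | starting material
2 | 2,6-dibromo-4-methoxybenzoic acid | COc1cc(Br)c(C(=O)O)c(Br)c1 | intermediate
3 | 5-bromo-2,4-dihydroxybenzoic acid | OC(=O)c1cc(Br)c(O)cc1O | starting material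
4 | 4-methoxybenzyl 5-bromo-2,4-bis[(4-methoxybenzyl)oxy]benzoate | COc1ccc(COC(=O)c2cc(Br)c(OCc3ccc(OC)cc3)cc2OCc2ccc(OC)cc2)cc1 | intermediate
5 | potassium 5-bromo-2,4-bis[(4-methoxybenzyl)oxy]benzoate (not isolated) | [K+].[O-]C(=O)c1cc(Br)c(OCc2ccc(OC)cc2)cc1OCc1ccc(OC)cc1 | intermediate
6 | 5-hydroxy-2,4-bis[(4-methoxybenzyl)oxy]benzoic acid | OC(=O)c1cc(O)c(OCc2ccc(OC)cc2)cc1OCc1ccc(OC)cc1 | intermediate
7 | 2-bromo-6-{5-carboxy-2,4-bis[(4-methoxybenzyl)oxy]phenoxy}-4-methoxybenzoic acid | COc1cc(Br)c(C(=O)O)c(Oc2cc(C(=O)O)c(OCc3ccc(OC)cc3)cc2OCc2ccc(OC)cc2)c1 | intermediate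
8 | (6R)-6-methyloxan-2-one, (R)-δ-hexalactone | C[C@@H]1CCCC(=O)O1 | starting material
9 | (6R)-1-[dimethyl(oxo)-λ6-sulfanylidene]-6-hydroxyheptan-2-one | C[C@@H](O)CCCC(=O)C=S(C)(C)=O | intermediate
10 | 2-bromo-6-{3-carboxy-2-[(6R)-6-hydroxy-2-oxoheptyl]-4,6-bis[(4-methoxybenzyl)oxy]phenoxy}-4-methoxybenzoic acid (not isolated) | COc1cc(Br)c(C(=O)O)c(Oc2c(CC(=O)CCC[C@@H](C)O)c(C(=O)O)c(OCc3ccc(OC)cc3)cc2OCc2ccc(OC)cc2)c1 | intermediate
11 | 2-bromo-6-{[(3S,6'R)-6,8-dihydroxy-6'-methyl-1-oxospiro[isochromane-3,2'-oxan]-5-yl]oxy}-4-methoxybenzoic acid | COc1cc(Br)c(C(=O)O)c(Oc2c(O)cc(O)c3c2C[C@]2(CCC[C@@H](C)O2)OC3=O)c1 | intermediate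
12 | bromo-depsidone: dibenzo[b,e][1,4]dioxepin-11-one with ring A carrying Br (ortho to the ester carbonyl) and OMe, ring B carrying a free OH and fused to the δ-lactone that is spiro-linked (S) to (6R)-6-methyloxane | Brc1cc(OC)cc2c1C(=O)Oc1cc(O)c3c(c1O2)C[C@]1(CCC[C@@H](C)O1)OC3=O | intermediate
13 | heptan-2-one | CCCCCC(C)=O | starting material
14 | (hept-1-en-2-yloxy)trimethylsilane | CCCCCC(=C)O[Si](C)(C)C | intermediate
15 | CNP0301127.1: compound 12 with 2-oxoheptyl in place of Br; spiro centre S, methyl-bearing oxane carbon R | CCCCCC(=O)Cc1cc(OC)cc2c1C(=O)Oc1cc(O)c3c(c1O2)C[C@]1(CCC[C@@H](C)O1)OC3=O | target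

**Step count and risks**

Total: 9 steps. Longest linear sequence: 6 steps (3 → 4 → 6 → 7 → 11 → 12 → 15; steps 2, 3, 4, 6, 7, 9).

Steps most likely to fail:

Step 6. The C–H metalation site is flanked by the carboxyl and the aryloxy group, the free acids can protonate the ylide (leading to O-alkylation), and part of the material may stop as an isocoumarin that does not spirocyclise readily. The fallback sets out from 7 and 9 and returns at 11. It separates C–C bond formation from spirocyclisation and goes through an isolated isocoumarin. Ylide 9 is silylated (tBuMe2SiCl, imidazole, DMF) to (6R)-6-[(tert-butyldimethylsilyl)oxy]-1-[dimethyl(oxo)-λ6-sulfanylidene]heptan-2-one F1. F1 and 7 are coupled under the dehydrating conditions of the known isocoumarin synthesis ([Cp*RhCl2]2, AgSbF6, ClCH2CH2Cl, 80 °C) to give 2-bromo-6-({3-[(4R)-4-[(tert-butyldimethylsilyl)oxy]pentyl]-6,8-bis[(4-methoxybenzyl)oxy]-1-oxo-1H-isochromen-5-yl}oxy)-4-methoxybenzoic acid F2. Aqueous LiOH opens the enol lactone of F2 to the keto carboxylate, and CF3CO2H/H2O/anisole then removes the silyl and PMB groups and closes the spiroketal lactone under the same thermodynamic control to give 11.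

Step 9. The aryl bromide is ortho to the ester carbonyl, and any enolate of the product can attack the depsidone ester and rearrange it to an isocoumarin. The fallback sets out from 12 and returns at 15 with the coupling polarity inverted. Miyaura borylation (B2pin2, Pd(dppf)Cl2, KOAc, dioxane, 80 °C) gives the pinacol boronate of the depsidone F3. F3 is coupled with commercial 1-bromoheptan-2-one as an α-keto electrophile (Pd(OAc)2, P(o-tol)3, K3PO4·H2O, THF, rt), so the aryl carbon is the nucleophile and no ketone enolate is generated.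

Step 4. Mono-substitution of the hindered dibromo acid by an oxidation-sensitive phenol may be slow or over-run. The fallback sets out from 6 and returns at 7, replacing copper catalysis by a nucleophilic aromatic substitution. Commercial 1-bromo-3-fluoro-5-methoxybenzene is formylated (LiN(iPr)2, THF, −78 °C; DMF) to 2-bromo-6-fluoro-4-methoxybenzaldehyde F4. The aldehyde-activated fluoride of F4 is displaced by the phenoxide of 6 (K2CO3, DMF, 70 °C) to give 5-(3-bromo-2-formyl-5-methoxyphenoxy)-2,4-bis[(4-methoxybenzyl)oxy]benzoic acid F5. Pinnick oxidation of F5 (NaClO2, NaH2PO4, 2-methylbut-2-ene, tBuOH/H2O) gives 7.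

**Further compounds**

F1 | step 6 | (6R)-6-[(tert-butyldimethylsilyl)oxy]-1-[dimethyl(oxo)-λ6-sulfanylidene]heptan-2-one | C[C@@H](O[Si](C)(C)C(C)(C)C)CCCC(=O)C=S(C)(C)=O
F2 | step 6 | 2-bromo-6-({3-[(4R)-4-[(tert-butyldimethylsilyl)oxy]pentyl]-6,8-bis[(4-methoxybenzyl)oxy]-1-oxo-1H-isochromen-5-yl}oxy)-4-methoxybenzoic acid | COc1cc(Br)c(C(=O)O)c(Oc2c3C=C(CCC[C@@H](C)O[Si](C)(C)C(C)(C)C)OC(=O)c3c(OCc3ccc(OC)cc3)cc2OCc2ccc(OC)cc2)c1
F3 | step 9 | pinacol boronate of the depsidone (compound 12 with 4,4,5,5-tetramethyl-1,3,2-dioxaborolan-2-yl in place of Br) | CC1(C)OB(OC1(C)C)c1cc(OC)cc2c1C(=O)Oc1cc(O)c3c(c1O2)C[C@]1(CCC[C@@H](C)O1)OC3=O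
F4 | step 4 | 2-bromo-6-fluoro-4-methoxybenzaldehyde | COc1cc(F)c(C=O)c(Br)c1
F5 | step 4 | 5-(3-bromo-2-formyl-5-methoxyphenoxy)-2,4-bis[(4-methoxybenzyl)oxy]benzoic acid | COc1cc(Br)c(C=O)c(Oc2cc(C(=O)O)c(OCc3ccc(OC)cc3)cc2OCc2ccc(OC)cc2)c1
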